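The furofuran is cut across ring A: the C2–O3–C4 unit of ring A is a carbonyl ylide (aryl A aldehyde carbon, oxygen, CH2) lying over the C1–C5 ring-fusion bond, which in the precursor is the C1=C5 alkene of a ring B butenolide (C8 carbonyl, aryl B on C6). One [3+2] cycloaddition forms C1–C2 and C4–C5, closes ring A and sets C1, C2 and C5 from the single C6 stereocentre. The precursors are (S)-5-(3,4,5-trimethoxyphenyl)furan-2(5H)-one and an α-chlorobenzyl (trimethylsilyl)methyl ether of the allyl-protected aryl A aldehyde. Reduction of C8 to CH2 and deallylation finish the synthesis.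

Key step: step 5

Remarks on the chemistry
- Numbering: 3,7-dioxabicyclo[3.3.0]octane. C1 and C5 are the bridgeheads. Ring A is C1, C2 (aryl A = 3-hydroxy-4,5-dimethoxyphenyl), O3, C4H2, C5. Ring B is C5, C6 (aryl B = 3,4,5-trimethoxyphenyl), O7, C8, C1.
- Descriptors: the target is the exo,exo isomer (1R,2S,5R,6S). The same arrangement in space changes label along the route by CIP priority only: the carbinol centre is (R) in alkynol 3 and (S) in 4 and 5; C1 is (S) in 11 and 12 and (R) in 14 and 15.
- Precursor design: the aryl A phenol is carried as an allyl ether. A benzyl ether would have to be removed by hydrogenolysis in the presence of the benzylic C2–O3 and C6–O7 bonds, which Pd/H2 can also cleave.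
- Precursor design: the ylide is released with the anhydrous, weakly basic fluoride source Bu4N[Ph3SiF2] at low temperature, because the C6–H of the butenolide is acidic.
- Assumption: both antipodes of the ProPhenol ligand are available; the one whose dizinc complex delivers the alkynyl group to the Si face of aldehyde 1 is used, and the sense is confirmed once on 3 (MTPA esters, chiral HPLC).

Step 1
Reactants: 1 3,4,5-trimethoxybenzaldehyde; 2 methyl propiolate
Product: 3 methyl (R)-4-hydroxy-4-(3,4,5-trimethoxyphenyl)but-2-ynoate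
Conditions: ProPhenol (10 mol%, antipode giving Si-face attack), ZnMe2 (3 equiv), 2 (3 equiv), PhMe, 0–4 °C; aq. NH4Cl
Reagents that add atoms: none
Why: Catalytic asymmetric alkynylation of an aldehyde by the zinc alkynylide of 2 inside the chiral dinuclear zinc–ProPhenol pocket, a reaction class suited to aryl aldehydes and propiolates; Si-face attack sets the carbinol centre (the future C6) as (R).

Step 2
Reactants: 3 methyl (R)-4-hydroxy-4-(3,4,5-trimethoxyphenyl)but-2-ynoate
Product: 5 (S)-5-(3,4,5-trimethoxyphenyl)furan-2(5H)-one, via Z-hydroxy enoate 4 (not isolated)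
Conditions: H2 (1 atm), Pd/CaCO3 poisoned with Pb(OAc)2, quinoline (cat.), EtOAc, 0 °C to rt; filter, dilute acid wash; PPTS (cat.), CH2Cl2, rt
Reagents that add atoms: none
Why: Syn semihydrogenation on poisoned palladium gives the Z-enoate 4, whose hydroxyl lies next to the ester and closes the butenolide by intramolecular transesterification (5-exo-trig lactonisation), leaving the carbinol centre untouched.

Step 3
Reactants: 6 3-hydroxy-4,5-dimethoxybenzaldehyde
Product: 7 3-(allyloxy)-4,5-dimethoxybenzaldehyde
Conditions: allyl bromide, K2CO3, DMF, rt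
Reagents that add atoms: allyl bromide, C=CCBr
Why: Williamson ether synthesis on the only acidic group; the allyl ether should tolerate dry HCl, fluoride, iBu2AlH and Et3SiH/BF3·OEt2 and is later removed without hydrogen.

Step 4
Reactants: 7 3-(allyloxy)-4,5-dimethoxybenzaldehyde; 8 (trimethylsilyl)methanol
Product: 9 [3-(allyloxy)-4,5-dimethoxyphenyl](chloro)methyl (trimethylsilyl)methyl ether (racemic)
Conditions: HCl (g), CaCl2, CH2Cl2, −10 to 0 °C; filter and evaporate under Ar; use crude at once
Reagents that add atoms: hydrogen chloride, Cl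
Why: Classical α-chloro ether synthesis, in which the hemiacetal of 7 and 8 exchanges hydroxyl for chloride under dry HCl while CaCl2 binds the water; the new centre is racemic, which does not matter because it becomes planar in the ylide.

Step 5
Reactants: 5 (S)-5-(3,4,5-trimethoxyphenyl)furan-2(5H)-one; 9 [3-(allyloxy)-4,5-dimethoxyphenyl](chloro)methyl (trimethylsilyl)methyl ether
Product: 11 exo,exo-(1S,2S,5R,6S)-2-[3-(allyloxy)-4,5-dimethoxyphenyl]-6-(3,4,5-trimethoxyphenyl)-3,7-dioxabicyclo[3.3.0]octan-8-one, via carbonyl ylide 10 (not isolated)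
Conditions: Bu4N[Ph3SiF2] (1.5 equiv), 9 (2 equiv, slow addition), 4 Å MS, MeCN/CH2Cl2, −30 to 0 °C
Reagents that add atoms: none
Why: Proposed new method: fluoride attacks silicon while chloride leaves from the benzylic carbon of 9 (a 1,3-elimination eased by the electron-rich aryl A ring), giving the planar ylide 10, which adds suprafacially across C1=C5 of 5 in a concerted but asynchronous [3+2] cycloaddition; the closest known reaction type is the fluoride-triggered 1,3-elimination of α-chloroalkyl silylmethyl ethers and capture of the resulting non-stabilised carbonyl ylides by acrylates, enones and maleates, and new here is an aryl-substituted ylide meeting a chiral, base-sensitive γ-aryl butenolide. Ring A is closed by the cycloaddition itself, C4–C5 and C1–C2 forming in one event with C4–C5 leading, not by a later cyclisation. Regiochemistry follows ylide polarity: the carbanion-like CH2 terminus (larger HOMO coefficient) bonds to the β-carbon C5 and the benzylic terminus to the α-carbon C1, so that developing charge sits on the lactone enolate and on the oxocarbenium carbon stabilised by aryl A. C1 and C5 are cis because both bonds form on one face of the ring-locked cis alkene, and that face is the one anti to aryl B, so the existing C6 centre fixes the absolute configuration of C5 and C1. C2 is set by the E geometry of the ylide together with the exo transition state, in which O3 and aryl A point away from the lactone ring, placing aryl A trans to C8. The step needs regio-, face- and exo-selectivity and an intact C6 centre; polarity and sterics should provide the first three, and the weakly basic anhydrous fluoride source, low temperature and slow addition of 9 guard the acidic C6–H.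

Step 6
Reactants: 11 exo,exo-(1S,2S,5R,6S)-2-[3-(allyloxy)-4,5-dimethoxyphenyl]-6-(3,4,5-trimethoxyphenyl)-3,7-dioxabicyclo[3.3.0]octan-8-one
Product: 12 (1S,2S,5R,6S)-2-[3-(allyloxy)-4,5-dimethoxyphenyl]-6-(3,4,5-trimethoxyphenyl)-3,7-dioxabicyclo[3.3.0]octan-8-ol (C8 anomers)
Conditions: iBu2AlH (1.2 equiv), CH2Cl2, −78 °C; aq. potassium sodium tartrate
Reagents that add atoms: none
Why: Partial reduction of a γ-lactone to the lactol with one hydride equivalent at −78 °C, where the tetrahedral aluminium alkoxide persists until work-up; C8 becomes a hemiacetal centre of no consequence, and the ethers, the allyl group and the four set centres are untouched.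

Step 7
Reactants: 12 (1S,2S,5R,6S)-2-[3-(allyloxy)-4,5-dimethoxyphenyl]-6-(3,4,5-trimethoxyphenyl)-3,7-dioxabicyclo[3.3.0]octan-8-ol
Product: 14 exo,exo-(1R,2S,5R,6S)-2-[3-(allyloxy)-4,5-dimethoxyphenyl]-6-(3,4,5-trimethoxyphenyl)-3,7-dioxabicyclo[3.3.0]octane, via C8 oxocarbenium ion 13 (not isolated)
Conditions: Et3SiH (3 equiv), BF3·OEt2 (1.5 equiv), CH2Cl2, −78 to −40 °C; aq. NaHCO3
Reagents that add atoms: none
Why: Lewis-acid-mediated ionic hydrogenation of a lactol, in which BF3 ionises the anomeric C8–OH to the oxocarbenium ion 13 and Et3SiH delivers hydride to C8; at −78 °C the benzylic C2–O3 and C6–O7 bonds should ionise far more slowly, so no stereocentre is touched.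

Step 8
Reactants: 14 exo,exo-(1R,2S,5R,6S)-2-[3-(allyloxy)-4,5-dimethoxyphenyl]-6-(3,4,5-trimethoxyphenyl)-3,7-dioxabicyclo[3.3.0]octane
Product: 15 exo,exo-(1R,2S,5R,6S)-2-(3-hydroxy-4,5-dimethoxyphenyl)-6-(3,4,5-trimethoxyphenyl)-3,7-dioxabicyclo[3.3.0]octane (CNP0181235.1)
Conditions: Pd(PPh3)4 (5 mol%), morpholine (5 equiv), THF, rt
Reagents that add atoms: none
Why: Tsuji–Trost-type deallylation, in which zerovalent palladium ionises the allyl aryl ether to a π-allyl complex and the phenoxide and morpholine captures the allyl group; the furofuran ethers are benzylic but not allylic and stay inert, so no stereocentre is at risk.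

Compound list
1 | 3,4,5-trimethoxybenzaldehyde | COc1cc(C=O)cc(OC)c1OC | starting material
2 | methyl propiolate | C#CC(=O)OC | starting material
3 | methyl (R)-4-hydroxy-4-(3,4,5-trimethoxyphenyl)but-2-ynoate | COC(=O)C#C[C@H](O)c1cc(OC)c(OC)c(OC)c1 | intermediate
4 | methyl (S,Z)-4-hydroxy-4-(3,4,5-trimethoxyphenyl)but-2-enoate (not isolated) | COC(=O)/C=C\[C@H](O)c1cc(OC)c(OC)c(OC)c1 | intermediate
5 | (S)-5-(3,4,5-trimethoxyphenyl)furan-2(5H)-one | O=C1C=C[C@@H](c2cc(OC)c(OC)c(OC)c2)O1 | intermediate
6 | 3-hydroxy-4,5-dimethoxybenzaldehyde | COc1cc(C=O)cc(O)c1OC | starting material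
7 | 3-(allyloxy)-4,5-dimethoxybenzaldehyde | COc1cc(C=O)cc(OCC=C)c1OC | intermediate
8 | (trimethylsilyl)methanol | C[Si](C)(C)CO | starting material
9 | [3-(allyloxy)-4,5-dimethoxyphenyl](chloro)methyl (trimethylsilyl)methyl ether (racemic) | C[Si](C)(C)COC(Cl)c1cc(OC)c(OC)c(OCC=C)c1 | intermediate
10 | (E)-carbonyl ylide ArCH=O(+)–CH2(−), Ar = 3-(allyloxy)-4,5-dimethoxyphenyl (not isolated) | [CH2-]/[O+]=C/c1cc(OC)c(OC)c(OCC=C)c1 | intermediate
11 | exo,exo-(1S,2S,5R,6S)-2-[3-(allyloxy)-4,5-dimethoxyphenyl]-6-(3,4,5-trimethoxyphenyl)-3,7-dioxabicyclo[3.3.0]octan-8-one | COc1cc([C@H]2OC[C@H]3[C@@H]2C(=O)O[C@@H]3c2cc(OC)c(OC)c(OC)c2)cc(OCC=C)c1OC | intermediate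
12 | (1S,2S,5R,6S)-2-[3-(allyloxy)-4,5-dimethoxyphenyl]-6-(3,4,5-trimethoxyphenyl)-3,7-dioxabicyclo[3.3.0]octan-8-ol (C8 anomers) | COc1cc([C@H]2OC[C@H]3[C@@H]2C(O)O[C@@H]3c2cc(OC)c(OC)c(OC)c2)cc(OCC=C)c1OC | intermediate
13 | C8 oxocarbenium ion derived from 12 (not isolated) | COc1cc([C@H]2OC[C@H]3[C@@H]2C=[O+][C@@H]3c2cc(OC)c(OC)c(OC)c2)cc(OCC=C)c1OC | intermediate
14 | exo,exo-(1R,2S,5R,6S)-2-[3-(allyloxy)-4,5-dimethoxyphenyl]-6-(3,4,5-trimethoxyphenyl)-3,7-dioxabicyclo[3.3.0]octane | COc1cc([C@H]2OC[C@H]3[C@@H]2CO[C@@H]3c2cc(OC)c(OC)c(OC)c2)cc(OCC=C)c1OC | intermediate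
15 | exo,exo-(1R,2S,5R,6S)-2-(3-hydroxy-4,5-dimethoxyphenyl)-6-(3,4,5-trimethoxyphenyl)-3,7-dioxabicyclo[3.3.0]octane (CNP0181235.1) | COc1cc([C@H]2OC[C@H]3[C@@H]2CO[C@@H]3c2cc(OC)c(OC)c(OC)c2)cc(O)c1OC | target

Total step count: 8.
Longest linear sequence: 6 steps (steps 1, 2, 5, 6, 7, 8 from aldehyde 1; equally steps 3, 4, 5, 6, 7, 8 from aldehyde 6).

Steps most likely to fail

1. Step 5 (proposed new method). What may go wrong:
- The ylide or fluoride removes the acidic C6–H of 5 faster than cycloaddition occurs, causing loss of enantiopurity and tautomerisation to the hydroxyfuran.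
- The ylide closes to the oxirane or dimerises before it meets the dipolarophile.
- Material leaks into the endo or the regioisomeric mode.

Fallback, known chemistry with a different approach: stepwise conjugate addition–aldol on a chiral acetal butenolide, then reductive unmasking and double cycloetherification. It sets out from aldehydes 1 and 7 and comes back to the route at 14; steps 6 and 7 fall away and step 8 follows. Aldehyde 1 is converted with propane-1,3-dithiol and BF3·OEt2 into 2-(3,4,5-trimethoxyphenyl)-1,3-dithiane F1. Its lithio derivative (n-BuLi, THF, −78 °C) adds to the β-carbon of commercial (5R)-5-[(1R,2S,5R)-menthyloxy]furan-2(5H)-one anti to the menthyloxy group, and the lactone enolate is trapped in the same flask by 7 anti to the new substituent. This should give the trans,trans lactone (3S,4R,5R)-3-{[3-(allyloxy)-4,5-dimethoxyphenyl](hydroxy)methyl}-5-[(1R,2S,5R)-menthyloxy]-4-[2-(3,4,5-trimethoxyphenyl)-1,3-dithian-2-yl]dihydrofuran-2(3H)-one F2, which already holds C1 and C5 in the required sense. MeI/CaCO3 in aqueous MeCN frees the ketone (3S,4R,5R)-3-{[3-(allyloxy)-4,5-dimethoxyphenyl](hydroxy)methyl}-5-[(1R,2S,5R)-menthyloxy]-4-(3,4,5-trimethoxybenzoyl)dihydrofuran-2(3H)-one F3. LiAlH4 reduces ketone, lactone and acetal to (2R,3R)-2-{[3-(allyloxy)-4,5-dimethoxyphenyl](hydroxy)methyl}-3-[hydroxy(3,4,5-trimethoxyphenyl)methyl]butane-1,4-diol F4. Camphorsulfonic acid in CH2Cl2 then closes both tetrahydrofuran rings through the aryl-stabilised benzylic cations, under thermodynamic control, to the exo,exo ether 14.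

2. Step 4. What may go wrong:
- The HCl addition stalls at the hemiacetal or acetal stage.
- The labile chloro ether reverts to aldehyde and alcohol when HCl is removed.
- Traces of water hydrolyse it before use.

Fallback, a different approach through an isolable acetal instead of direct hydrochlorination: it sets out from 7 and 8 and comes back at 9. Aldehyde 7 is condensed with two equivalents of 8 (TsOH cat., benzene, Dean–Stark) to 1-(allyloxy)-5-{bis[(trimethylsilyl)methoxy]methyl}-2,3-dimethoxybenzene F5. One alkoxy group is then exchanged for chloride with acetyl chloride (ZnCl2 cat., CH2Cl2, 0 °C), a standard acetal-to-α-chloro-ether cleavage that produces neither water nor free HCl. The resulting 9 goes into step 5 after evaporation.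

3. Step 7. What may go wrong:
- BF3 ionises the benzylic C2–O3 or C6–O7 bond, with epimerisation at C2 or C6.
- The opened cation is captured by hydride, giving reductive ring opening.

Fallback, a different approach by full reduction and base-mediated ring closure instead of acidic deoxygenation: it sets out from lactone 11 and comes back at 14, so step 6 falls away too. LiAlH4 (THF, 0 °C) opens 11 to the diol [(2S,3R,4R)-2-[3-(allyloxy)-4,5-dimethoxyphenyl]-4-[(S)-hydroxy(3,4,5-trimethoxyphenyl)methyl]tetrahydrofuran-3-yl]methanol F6. MsCl (1.1 equiv) in pyridine at 0 °C sulfonylates the primary hydroxyl selectively to the mesylate [(2S,3R,4R)-2-[3-(allyloxy)-4,5-dimethoxyphenyl]-4-[(S)-hydroxy(3,4,5-trimethoxyphenyl)methyl]tetrahydrofuran-3-yl]methyl methanesulfonate F7. On warming, the C6 hydroxyl displaces the mesylate (5-exo-tet), which closes ring B with retention at C6 and gives 14 without Lewis acid.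

Further compounds
F1 | step 5 | 2-(3,4,5-trimethoxyphenyl)-1,3-dithiane | COc1cc(C2SCCCS2)cc(OC)c1OC
F2 | step 5 | (3S,4R,5R)-3-{[3-(allyloxy)-4,5-dimethoxyphenyl](hydroxy)methyl}-5-[(1R,2S,5R)-menthyloxy]-4-[2-(3,4,5-trimethoxyphenyl)-1,3-dithian-2-yl]dihydrofuran-2(3H)-one (carbinol epimers) | C[C@@H]1CC[C@H]([C@@H](C1)O[C@H]2[C@H](C3(c4cc(OC)c(OC)c(OC)c4)SCCCS3)[C@@H](C(O)c3cc(OC)c(OC)c(OCC=C)c3)C(=O)O2)C(C)C
F3 | step 5 | (3S,4R,5R)-3-{[3-(allyloxy)-4,5-dimethoxyphenyl](hydroxy)methyl}-5-[(1R,2S,5R)-menthyloxy]-4-(3,4,5-trimethoxybenzoyl)dihydrofuran-2(3H)-one (carbinol epimers) | C[C@@H]1CC[C@H]([C@@H](C1)O[C@H]2[C@H](C(=O)c3cc(OC)c(OC)c(OC)c3)[C@@H](C(O)c3cc(OC)c(OC)c(OCC=C)c3)C(=O)O2)C(C)C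
F4 | step 5 | (2R,3R)-2-{[3-(allyloxy)-4,5-dimethoxyphenyl](hydroxy)methyl}-3-[hydroxy(3,4,5-trimethoxyphenyl)methyl]butane-1,4-diol (carbinol epimers) | OC[C@H](C(O)c1cc(OC)c(OC)c(OCC=C)c1)[C@H](CO)C(O)c1cc(OC)c(OC)c(OC)c1
F5 | step 4 | 1-(allyloxy)-5-{bis[(trimethylsilyl)methoxy]methyl}-2,3-dimethoxybenzene | C[Si](C)(C)COC(OC[Si](C)(C)C)c1cc(OC)c(OC)c(OCC=C)c1
F6 | step 7 | [(2S,3R,4R)-2-[3-(allyloxy)-4,5-dimethoxyphenyl]-4-[(S)-hydroxy(3,4,5-trimethoxyphenyl)methyl]tetrahydrofuran-3-yl]methanol | COc1cc([C@H]2OC[C@@H]([C@@H]2CO)[C@H](O)c2cc(OC)c(OC)c(OC)c2)cc(OCC=C)c1OC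
F7 | step 7 | [(2S,3R,4R)-2-[3-(allyloxy)-4,5-dimethoxyphenyl]-4-[(S)-hydroxy(3,4,5-trimethoxyphenyl)methyl]tetrahydrofuran-3-yl]methyl methanesulfonate | COc1cc([C@H]2OC[C@@H]([C@@H]2COS(C)(=O)=O)[C@H](O)c2cc(OC)c(OC)c(OC)c2)cc(OCC=C)c1OC
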